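## Retrosynthetic overview

1. The route rests on one feature: in benzofuran numbering (O1, C2 carrying the dimethoxyphenyl ring B, C3 carrying CH2OH, fused benzo ring A), C2 lies para to O4 of ring B. While O4 is still a free OH, Ag2O dehydrogenates the ArCH2 group that becomes C2 to a para-quinone methide, and the ring A phenol oxygen (future O1) adds to it. O1–C2 is the key disconnection and the dihydrofuran ring is the only ring made.
2. Ring A enters the closure with a nitrile at C5 in place of the cinnamyl chain. A 4-hydroxy-3-methoxycinnamate ring A is itself a classical substrate for Ag2O (side-chain radical coupling, ortho-quinone methide at C3), whereas a 4-cyanophenol is not. After the closure the nitrile is taken to the (E)-propenol by i-Bu2AlH, Wittig olefination and i-Bu2AlH. The C3 hydroxymethyl group is carried unprotected.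
3. C3 is set before the closure by alkylating the ring A arylacetyl imide of (R)-4-benzyloxazolidin-2-one with the ring B benzyl bromide, followed by LiBH4. C2 then follows from C3 in the closure (trans).
4. The ring A arylacetic acid comes from 4-hydroxy-3-methoxybenzonitrile by O-allylation, Claisen rearrangement, benzylation, ozonolysis and Pinnick oxidation.

Key step: step 11

Remark: the geometry of the exocyclic double bond of the quinone methide is left open, since both isomers close to the same product. (4R)-4-Benzyl-1,3-oxazolidin-2-one, [4-(benzyloxy)-3-methoxyphenyl]methanol and methyl (triphenylphosphoranylidene)acetate are taken as commercial.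

## Route

Step 1
Reactants: 1 4-hydroxy-3-methoxybenzonitrile; 2 allyl bromide
Product: 3 3-methoxy-4-(prop-2-en-1-yloxy)benzonitrile
Conditions: K2CO3, acetone, reflux
Reagents that add atoms: none
Why: Williamson ether synthesis, in which the cyanophenoxide formed by K2CO3 displaces bromide from the primary allylic halide by SN2.

Step 2
Reactants: 3 3-methoxy-4-(prop-2-en-1-yloxy)benzonitrile
Product: 4 4-hydroxy-3-methoxy-5-(prop-2-en-1-yl)benzonitrile
Conditions: N,N-diethylaniline, 200 °C
Reagents that add atoms: none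
Why: Aromatic Claisen rearrangement, whose [3,3]-shift can end only at C5, the one free ortho carbon (the other ortho carbon carries OMe, the para carbon the nitrile), after which tautomerisation returns the phenol.

Step 3
Reactants: 4 4-hydroxy-3-methoxy-5-(prop-2-en-1-yl)benzonitrile
Product: 5 4-(benzyloxy)-3-methoxy-5-(prop-2-en-1-yl)benzonitrile
Conditions: BnBr, K2CO3, DMF, 60 °C
Reagents that add atoms: benzyl bromide BrCc1ccccc1
Why: Williamson ether synthesis on the hindered but acidic phenoxide, which protects the phenol against ozone, chlorite and the enolate chemistry that follow.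

Step 4
Reactants: 5 4-(benzyloxy)-3-methoxy-5-(prop-2-en-1-yl)benzonitrile
Product: 7 4-(benzyloxy)-3-methoxy-5-(2-oxoethyl)benzonitrile, via ozonide 6 (not isolated)
Conditions: O3, CH2Cl2, −78 °C; then PPh3, −78 °C to rt
Reagents that add atoms: ozone [O-][O+]=O
Why: Ozonolysis with reductive work-up, in which ozone adds to the isolated terminal alkene far faster than to the nitrile-deactivated arene or the benzyl ether, PPh3 reduces the ozonide, and the enolisable arylacetaldehyde is carried on crude.

Step 5
Reactants: 7 4-(benzyloxy)-3-methoxy-5-(2-oxoethyl)benzonitrile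
Product: 8 [2-(benzyloxy)-5-cyano-3-methoxyphenyl]acetic acid
Conditions: NaClO2, NaH2PO4, 2-methyl-2-butene, t-BuOH–H2O, 0 °C to rt
Reagents that add atoms: sodium chlorite [Na+].[O-]Cl=O
Why: Pinnick oxidation, in which chlorous acid oxidises the aldehyde to the acid under buffered conditions while 2-methyl-2-butene removes the hypochlorous acid that would chlorinate the electron-rich ring.

Step 6
Reactants: 8 [2-(benzyloxy)-5-cyano-3-methoxyphenyl]acetic acid; 9 (4R)-4-benzyl-1,3-oxazolidin-2-one
Product: 11 4-(benzyloxy)-3-{2-[(4R)-4-benzyl-2-oxo-1,3-oxazolidin-3-yl]-2-oxoethyl}-5-methoxybenzonitrile, via mixed pivalic anhydride 10 (not isolated)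
Conditions: t-BuCOCl, Et3N, THF, −20 °C; then LiCl, 9, −20 °C to rt
Reagents that add atoms: pivaloyl chloride CC(C)(C)C(=O)Cl (its acyl group is held only in intermediate 10 and leaves again as pivalic acid)
Why: N-acylation of an oxazolidinone through a mixed anhydride, in which LiCl and Et3N generate the lithium-bound oxazolidinone anion that attacks the unhindered arylacetyl carbonyl of 10 and not the pivaloyl one; no stereocentre is formed.

Step 7
Reactants: 12 [4-(benzyloxy)-3-methoxyphenyl]methanol
Product: 13 1-(benzyloxy)-4-(bromomethyl)-2-methoxybenzene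
Conditions: PBr3, Et2O, 0 °C
Reagents that add atoms: phosphorus tribromide BrP(Br)Br
Why: Bromination of a benzylic alcohol with PBr3 through its phosphite ester and displacement by bromide; the electron-rich bromide is used at once without chromatography.

Step 8
Reactants: 11 4-(benzyloxy)-3-{2-[(4R)-4-benzyl-2-oxo-1,3-oxazolidin-3-yl]-2-oxoethyl}-5-methoxybenzonitrile; 13 1-(benzyloxy)-4-(bromomethyl)-2-methoxybenzene
Product: 15 4-(benzyloxy)-3-{(2R)-1-[(4R)-4-benzyl-2-oxo-1,3-oxazolidin-3-yl]-3-[4-(benzyloxy)-3-methoxyphenyl]-1-oxopropan-2-yl}-5-methoxybenzonitrile, via sodium enolate 14 (not isolated)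
Conditions: NaN(SiMe3)2, THF, −78 °C; then 13, −78 to −40 °C
Reagents that add atoms: sodium bis(trimethylsilyl)amide C[Si](C)(C)[N-][Si](C)(C)C.[Na+] (its sodium is held only in intermediate 14)
Why: Evans alkylation, in which the sodium-chelated Z-enolate 14 has one face covered by the C4 benzyl group of the (R)-auxiliary and the benzylic bromide adds to the other, setting the (R) centre that becomes C3.

Step 9
Reactants: 15 4-(benzyloxy)-3-{(2R)-1-[(4R)-4-benzyl-2-oxo-1,3-oxazolidin-3-yl]-3-[4-(benzyloxy)-3-methoxyphenyl]-1-oxopropan-2-yl}-5-methoxybenzonitrile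
Product: 16 4-(benzyloxy)-3-{(2R)-1-[4-(benzyloxy)-3-methoxyphenyl]-3-hydroxypropan-2-yl}-5-methoxybenzonitrile
Conditions: LiBH4, H2O (1 equiv), Et2O–THF, 0 °C
Reagents that add atoms: none
Why: Reductive cleavage of the N-acyloxazolidinone with LiBH4, in which hydride attacks the more electrophilic exocyclic carbonyl and takes it to the primary alcohol at 0 °C without enolising the α-aryl centre, while the nitrile and benzyl ethers are left alone.

Step 10
Reactants: 16 4-(benzyloxy)-3-{(2R)-1-[4-(benzyloxy)-3-methoxyphenyl]-3-hydroxypropan-2-yl}-5-methoxybenzonitrile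
Product: 17 4-hydroxy-3-[(2R)-1-hydroxy-3-(4-hydroxy-3-methoxyphenyl)propan-2-yl]-5-methoxybenzonitrile
Conditions: H2 (1 atm), Pd/C, EtOAc, rt
Reagents that add atoms: none
Why: Catalytic hydrogenolysis of the two aryl benzyl ethers, which on Pd/C in neutral EtOAc at 1 atm should be much faster than reduction of the aryl nitrile; the stereocentre is not touched.

Step 11
Reactants: 17 4-hydroxy-3-[(2R)-1-hydroxy-3-(4-hydroxy-3-methoxyphenyl)propan-2-yl]-5-methoxybenzonitrile
Product: 19 (2S,3R)-3-(hydroxymethyl)-2-(4-hydroxy-3-methoxyphenyl)-7-methoxy-2,3-dihydro-1-benzofuran-5-carbonitrile, via para-quinone methide 18 (not isolated)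
Conditions: Ag2O (1.5 equiv), CH2Cl2–acetone 4:1, 0.01 M, rt, dark
Reagents that add atoms: none
Why: Ag2O dehydrogenates the ring B phenol (phenoxyl radical, then loss of a second electron and the C2 proton) to para-quinone methide 18, whose exocyclic carbon is C2, as it is known to do with 4-alkyl-2-methoxyphenols. The ring A phenol, held next to C2 through the C3–C3a bond, adds to that carbon in a 5-exo-trig oxa-1,6-addition that restores the aromaticity of ring B and closes the dihydrofuran ring through O1–C2; the closest known reactions are the phenol capture of the quinone methide in oxidative 8–5 coupling of 4-hydroxycinnamyl phenols and the oxidative cyclisation of 2'-hydroxyisoflavans to pterocarpans. C2 is set under control of the existing C3 centre, the ring B aryl group ending anti to the C3 hydroxymethyl group, and since the addition is reversible through the ring B phenoxide the trans-(2S,3R) isomer is also the one that should accumulate. The step needs oxidation on ring B only, which the para nitrile of ring A secures by raising the oxidation potential of that phenol above that of the 4-alkylguaiacol ring and leaving it without a para benzylic hydrogen, whereas a 4-hydroxycinnamate ring A would be expected to be attacked by Ag2O at least as readily as ring B. The primary alcohol could close only an oxetane and should stay out, and the oxidant is kept near the stoichiometric amount so that the product phenol is not dehydrogenated further towards the benzofuran.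

Step 12
Reactants: 19 (2S,3R)-3-(hydroxymethyl)-2-(4-hydroxy-3-methoxyphenyl)-7-methoxy-2,3-dihydro-1-benzofuran-5-carbonitrile
Product: 20 (2S,3R)-2-(3,4-dimethoxyphenyl)-3-(hydroxymethyl)-7-methoxy-2,3-dihydro-1-benzofuran-5-carbonitrile
Conditions: MeI, K2CO3, acetone, rt
Reagents that add atoms: iodomethane CI
Why: Williamson O-methylation, in which K2CO3 deprotonates only the ring B phenol and not the primary alcohol, and iodomethane methylates it at room temperature, where base-induced reopening of the benzylic aryl ether is slow.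

Step 13
Reactants: 20 (2S,3R)-2-(3,4-dimethoxyphenyl)-3-(hydroxymethyl)-7-methoxy-2,3-dihydro-1-benzofuran-5-carbonitrile
Product: 22 (2S,3R)-2-(3,4-dimethoxyphenyl)-3-(hydroxymethyl)-7-methoxy-2,3-dihydro-1-benzofuran-5-carbaldehyde, via aldimine 21 (not isolated)
Conditions: i-Bu2AlH (3 equiv), CH2Cl2, −78 to −40 °C; then 1 M HCl, 0 °C
Reagents that add atoms: water O
Why: Partial reduction of a nitrile with i-Bu2AlH, in which, after the alcohol has consumed one equivalent, a single hydride adds to the nitrile to give the N-aluminated form of aldimine 21, which resists further reduction at low temperature and is hydrolysed to the aldehyde by the acidic work-up.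

Step 14
Reactants: 22 (2S,3R)-2-(3,4-dimethoxyphenyl)-3-(hydroxymethyl)-7-methoxy-2,3-dihydro-1-benzofuran-5-carbaldehyde; 23 methyl (triphenylphosphoranylidene)acetate
Product: 24 methyl (2E)-3-[(2S,3R)-2-(3,4-dimethoxyphenyl)-3-(hydroxymethyl)-7-methoxy-2,3-dihydro-1-benzofuran-5-yl]prop-2-enoate
Conditions: toluene, 80 °C
Reagents that add atoms: none
Why: Wittig reaction with a stabilised ylide, which should give the (E)-acrylate; the free alcohol does not interfere.

Step 15
Reactants: 24 methyl (2E)-3-[(2S,3R)-2-(3,4-dimethoxyphenyl)-3-(hydroxymethyl)-7-methoxy-2,3-dihydro-1-benzofuran-5-yl]prop-2-enoate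
Product: 25 Hierochin B, (2E)-3-[(2S,3R)-2-(3,4-dimethoxyphenyl)-3-(hydroxymethyl)-7-methoxy-2,3-dihydro-1-benzofuran-5-yl]prop-2-en-1-ol
Conditions: i-Bu2AlH (4 equiv), CH2Cl2, −78 °C; then aq. potassium sodium tartrate
Reagents that add atoms: none
Why: 1,2-Reduction of the α,β-unsaturated ester with i-Bu2AlH at −78 °C, which should give the allylic alcohol with the E double bond intact and leave the benzylic aryl ether and both stereocentres untouched.

## Compound list

1 | 4-hydroxy-3-methoxybenzonitrile | N#Cc1ccc(O)c(OC)c1 | starting material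
2 | allyl bromide (3-bromoprop-1-ene) | C=CCBr | starting material
3 | 3-methoxy-4-(prop-2-en-1-yloxy)benzonitrile | N#Cc1ccc(OCC=C)c(OC)c1 | intermediate
4 | 4-hydroxy-3-methoxy-5-(prop-2-en-1-yl)benzonitrile | N#Cc1cc(CC=C)c(O)c(OC)c1 | intermediate
5 | 4-(benzyloxy)-3-methoxy-5-(prop-2-en-1-yl)benzonitrile | N#Cc1cc(CC=C)c(OCc2ccccc2)c(OC)c1 | intermediate
6 | ozonide, 4-(benzyloxy)-3-methoxy-5-(1,2,4-trioxolan-3-ylmethyl)benzonitrile (formed in the flask) | N#Cc1cc(CC2OCOO2)c(OCc2ccccc2)c(OC)c1 | intermediate
7 | 4-(benzyloxy)-3-methoxy-5-(2-oxoethyl)benzonitrile | N#Cc1cc(CC=O)c(OCc2ccccc2)c(OC)c1 | intermediate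
8 | [2-(benzyloxy)-5-cyano-3-methoxyphenyl]acetic acid | N#Cc1cc(CC(=O)O)c(OCc2ccccc2)c(OC)c1 | intermediate
9 | (4R)-4-benzyl-1,3-oxazolidin-2-one | O=C1N[C@H](Cc2ccccc2)CO1 | starting material
10 | mixed pivalic anhydride, [2-(benzyloxy)-5-cyano-3-methoxyphenyl]acetic 2,2-dimethylpropanoic anhydride (formed in the flask) | N#Cc1cc(CC(=O)OC(=O)C(C)(C)C)c(OCc2ccccc2)c(OC)c1 | intermediate
11 | 4-(benzyloxy)-3-{2-[(4R)-4-benzyl-2-oxo-1,3-oxazolidin-3-yl]-2-oxoethyl}-5-methoxybenzonitrile | N#Cc1cc(CC(=O)N2C(=O)OC[C@H]2Cc2ccccc2)c(OCc2ccccc2)c(OC)c1 | intermediate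
12 | [4-(benzyloxy)-3-methoxyphenyl]methanol | COc1cc(CO)ccc1OCc1ccccc1 | starting material
13 | 1-(benzyloxy)-4-(bromomethyl)-2-methoxybenzene | COc1cc(CBr)ccc1OCc1ccccc1 | intermediate
14 | sodium (Z)-enolate of 11 (formed in the flask) | N#Cc1cc(/C=C(\[O-])N2C(=O)OC[C@H]2Cc2ccccc2)c(OCc2ccccc2)c(OC)c1.[Na+] | intermediate
15 | 4-(benzyloxy)-3-{(2R)-1-[(4R)-4-benzyl-2-oxo-1,3-oxazolidin-3-yl]-3-[4-(benzyloxy)-3-methoxyphenyl]-1-oxopropan-2-yl}-5-methoxybenzonitrile | N#Cc1cc([C@@H](Cc2ccc(OCc3ccccc3)c(OC)c2)C(=O)N2C(=O)OC[C@H]2Cc2ccccc2)c(OCc2ccccc2)c(OC)c1 | intermediate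
16 | 4-(benzyloxy)-3-{(2R)-1-[4-(benzyloxy)-3-methoxyphenyl]-3-hydroxypropan-2-yl}-5-methoxybenzonitrile | N#Cc1cc([C@@H](Cc2ccc(OCc3ccccc3)c(OC)c2)CO)c(OCc2ccccc2)c(OC)c1 | intermediate
17 | 4-hydroxy-3-[(2R)-1-hydroxy-3-(4-hydroxy-3-methoxyphenyl)propan-2-yl]-5-methoxybenzonitrile (key-step precursor) | N#Cc1cc([C@@H](Cc2ccc(O)c(OC)c2)CO)c(O)c(OC)c1 | intermediate
18 | para-quinone methide, 4-hydroxy-3-[(2R)-1-hydroxy-3-(3-methoxy-4-oxocyclohexa-2,5-dien-1-ylidene)propan-2-yl]-5-methoxybenzonitrile (formed in the flask) | N#Cc1cc([C@@H](C=C2C=CC(=O)C(OC)=C2)CO)c(O)c(OC)c1 | intermediate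
19 | (2S,3R)-3-(hydroxymethyl)-2-(4-hydroxy-3-methoxyphenyl)-7-methoxy-2,3-dihydro-1-benzofuran-5-carbonitrile (key-step product) | COc1cc([C@H]2Oc3c(OC)cc(C#N)cc3[C@@H]2CO)ccc1O | intermediate
20 | (2S,3R)-2-(3,4-dimethoxyphenyl)-3-(hydroxymethyl)-7-methoxy-2,3-dihydro-1-benzofuran-5-carbonitrile | COc1ccc([C@H]2Oc3c(OC)cc(C#N)cc3[C@@H]2CO)cc1OC | intermediate
21 | aldimine, [(2S,3R)-2-(3,4-dimethoxyphenyl)-5-(iminomethyl)-7-methoxy-2,3-dihydro-1-benzofuran-3-yl]methanol (held as its diisobutylaluminium derivative until the quench) | COc1ccc([C@H]2Oc3c(OC)cc(C=N)cc3[C@@H]2CO)cc1OC | intermediate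
22 | (2S,3R)-2-(3,4-dimethoxyphenyl)-3-(hydroxymethyl)-7-methoxy-2,3-dihydro-1-benzofuran-5-carbaldehyde | COc1ccc([C@H]2Oc3c(OC)cc(C=O)cc3[C@@H]2CO)cc1OC | intermediate
23 | methyl (triphenylphosphoranylidene)acetate | COC(=O)C=P(c1ccccc1)(c1ccccc1)c1ccccc1 | starting material
24 | methyl (2E)-3-[(2S,3R)-2-(3,4-dimethoxyphenyl)-3-(hydroxymethyl)-7-methoxy-2,3-dihydro-1-benzofuran-5-yl]prop-2-enoate | COc1ccc([C@H]2Oc3c(OC)cc(/C=C/C(=O)OC)cc3[C@@H]2CO)cc1OC | intermediate
25 | Hierochin B, (2E)-3-[(2S,3R)-2-(3,4-dimethoxyphenyl)-3-(hydroxymethyl)-7-methoxy-2,3-dihydro-1-benzofuran-5-yl]prop-2-en-1-ol | COc1ccc([C@H]2Oc3c(OC)cc(/C=C/CO)cc3[C@@H]2CO)cc1OC | target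

## Step count and risks

Total step count: 15. Longest linear sequence: 14 steps (steps 1–6 and 8–15, from 1 to 25); step 7 is a one-step side branch.

Steps most likely to fail:

Step 11 (oxidative closure). The ring B phenoxyl radical may couple through its free C5 or its oxygen faster than it is oxidised on to the quinone methide. The product, still a 4-alkylguaiacol, may also be dehydrogenated further towards the benzofuran. The fallback avoids any phenoxyl radical and any phenolic product: ring B is carried as its dimethyl ether and the C2 methylene is oxidised by hydride abstraction with DDQ, the reaction type known from the cyclisation of 2'-hydroxyisoflavans to pterocarpans. It sets out from imide 11. The sodium enolate of 11 (NaN(SiMe3)2, THF, −78 °C) is alkylated with commercial 3,4-dimethoxybenzyl bromide to give 4-(benzyloxy)-3-{(2R)-1-[(4R)-4-benzyl-2-oxo-1,3-oxazolidin-3-yl]-3-(3,4-dimethoxyphenyl)-1-oxopropan-2-yl}-5-methoxybenzonitrile F1. LiBH4 (Et2O–THF, 0 °C) should then give 4-(benzyloxy)-3-[(2R)-1-(3,4-dimethoxyphenyl)-3-hydroxypropan-2-yl]-5-methoxybenzonitrile F2, and H2 over Pd/C should give 3-[(2R)-1-(3,4-dimethoxyphenyl)-3-hydroxypropan-2-yl]-4-hydroxy-5-methoxybenzonitrile F3. DDQ (1.1 equiv, CH2Cl2, rt) should take hydride from the methylene para to the 4-methoxy group of ring B, and the cyanophenol oxygen closes on the cation anti to the C3 substituent. The product is 20, where the fallback rejoins the route; steps 8–12 are replaced.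

Step 8 (auxiliary alkylation). Facial selectivity may erode, the acidic α-aryl centre may epimerise under base, and the electron-rich bromide may self-alkylate before it meets the enolate. The fallback replaces auxiliary control with catalytic asymmetric hydrogenation and sets out from acid 8. Perkin condensation with commercial 4-(benzyloxy)-3-methoxybenzaldehyde (Ac2O, Et3N, 110 °C) should give (2E)-2-[2-(benzyloxy)-5-cyano-3-methoxyphenyl]-3-[4-(benzyloxy)-3-methoxyphenyl]prop-2-enoic acid F4. Hydrogenation with a cationic iridium catalyst [Ir(cod)(L)]BArF (L = chiral spiro phosphine–oxazoline ligand, antipode chosen to give the R acid; H2, Et3N, MeOH) should give (2R)-2-[2-(benzyloxy)-5-cyano-3-methoxyphenyl]-3-[4-(benzyloxy)-3-methoxyphenyl]propanoic acid F5. BH3·SMe2 (THF, 0 °C) reduces the acid and not the nitrile, giving alcohol 16, where the fallback rejoins the route; steps 6–9 are replaced.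

Step 10 (debenzylation). The aryl nitrile may be hydrogenated to the benzylamine on the palladium surface alongside debenzylation. The fallback is a Lewis acid debenzylation with no hydrogen and no metal surface. From 16, BCl3 with pentamethylbenzene as benzyl cation scavenger (CH2Cl2, −78 °C) should cleave both aryl benzyl ethers while the aryl methyl ethers and the nitrile stay, giving 17 directly; no new compound is made.

## Further compounds

F1 | step 11 | 4-(benzyloxy)-3-{(2R)-1-[(4R)-4-benzyl-2-oxo-1,3-oxazolidin-3-yl]-3-(3,4-dimethoxyphenyl)-1-oxopropan-2-yl}-5-methoxybenzonitrile | N#Cc1cc([C@@H](Cc2ccc(OC)c(OC)c2)C(=O)N2C(=O)OC[C@H]2Cc2ccccc2)c(OCc2ccccc2)c(OC)c1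
F2 | step 11 | 4-(benzyloxy)-3-[(2R)-1-(3,4-dimethoxyphenyl)-3-hydroxypropan-2-yl]-5-methoxybenzonitrile | N#Cc1cc([C@@H](Cc2ccc(OC)c(OC)c2)CO)c(OCc2ccccc2)c(OC)c1
F3 | step 11 | 3-[(2R)-1-(3,4-dimethoxyphenyl)-3-hydroxypropan-2-yl]-4-hydroxy-5-methoxybenzonitrile | N#Cc1cc([C@@H](Cc2ccc(OC)c(OC)c2)CO)c(O)c(OC)c1
F4 | step 8 | (2E)-2-[2-(benzyloxy)-5-cyano-3-methoxyphenyl]-3-[4-(benzyloxy)-3-methoxyphenyl]prop-2-enoic acid | OC(=O)/C(=C/c1ccc(OCc2ccccc2)c(OC)c1)c1cc(C#N)cc(OC)c1OCc1ccccc1
F5 | step 8 | (2R)-2-[2-(benzyloxy)-5-cyano-3-methoxyphenyl]-3-[4-(benzyloxy)-3-methoxyphenyl]propanoic acid | N#Cc1cc([C@@H](Cc2ccc(OCc3ccccc3)c(OC)c2)C(=O)O)c(OCc2ccccc2)c(OC)c1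
F0 | step 10 | none | none
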